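**Retrosynthetic overview**

- Feature: the seven-membered ring C1–C10–C9–C8–C7–C6–C5 carries its C8 methyl "para" to the angular carbon C1 and is fused through C1–C5 to a cyclopentane oxygenated at C4. This is a p-tolyl ring plus a C5–C4(=O)–C3–C2 diazoketone tether (C1 angular-methyl carbon, C2/C3 ring CH2, C4 isopropyl carbinol, C5 ring-fusion CH, C6 aroyloxy CH, C7=C8(Me), C9 acetoxy CH, C10 CH2).
- Late disconnections: the C6 aroyl and C9 acetyl esters; the cis C6/C9 oxygens from a singlet-oxygen [4+2] adduct of the C6=C7–C8=C9 diene; the C4–isopropyl bond from organocerium addition to the C4 ketone.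
- Middle: C5–H by kinetic enolate protonation; C1–CH3 by enantioselective copper-catalysed conjugate addition to the C5=C1 enone, which sets the absolute configuration.
- Key disconnection: C5–C1 and C5–C6 by intramolecular Buchner reaction of 1-diazo-4-(4-methylphenyl)butan-2-one. The cyclopentanone and the cycloheptatriene both form in this one operation; no carbocycle is closed afterwards.

Key step: step 3

Remark: C1–C10 in the text are the skeleton labels above, α is the face of H-5 and β the face of the C1 methyl, compound names use azulene locants, and the ligand antipode in step 5 is the one that gives the (3aR) product, to be matched by experiment.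

**Route**

Step 1
Reactants: 1 3-(4-methylphenyl)propanoic acid
Product: 2 3-(4-methylphenyl)propanoyl chloride
Conditions: (COCl)2, DMF (cat.), CH2Cl2, 0 °C → rt
Reagents that add atoms: oxalyl chloride ClC(=O)C(=O)Cl
Why: Standard acid chloride formation through the Vilsmeier-type chloroiminium species; no stereocentre is involved.

Step 2
Reactants: 2 3-(4-methylphenyl)propanoyl chloride; 3 (trimethylsilyl)diazomethane
Product: 4 1-diazo-4-(4-methylphenyl)butan-2-one
Conditions: 3 (2 equiv), THF/MeCN (1:1), 0 °C
Reagents that add atoms: none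
Why: C-acylation of the silyl diazoalkane with loss of the silyl group as its chloride gives the terminal α-diazoketone (the acylation stage of an Arndt–Eistert sequence) without handling diazomethane.

Step 3
Reactants: 4 1-diazo-4-(4-methylphenyl)butan-2-one
Product: 6 rac-6-methyl-3,8a-dihydroazulen-1(2H)-one, via norcaradiene tautomer 5 (not isolated)
Conditions: Rh2(OAc)4 (0.5 mol%), CH2Cl2, reflux, slow addition of 4 (≤0.01 M), acid-free; filtration through neutral alumina
Reagents that add atoms: none
Why: Rh2(OAc)4 expels N2 from 4 to give an electrophilic rhodium carbenoid at C5, which adds in a [2+1] sense across the ipso–ortho (C1–C6) π bond of the tethered tolyl ring; this is the intramolecular Buchner reaction, known for 1-diazo-4-arylbutan-2-ones. The cyclopentanone closes by formation of the C5–C1 bond in this cyclopropanation, the three-atom tether making it a strain-free five-ring closure onto the ipso carbon. The seven-membered ring arises by thermal 6π disrotatory electrocyclic opening of norcaradiene 5, which breaks the former arene bond C1–C6 and leaves C5 inserted into the ring. The only stereocentre that remains, C5, forms racemic and is erased in step 4, so no stereocontrol is asked of this step. The selectivity needed is cycloaddition over formal aromatic C–H insertion (which would end in a 2-tetralone); the carboxylate-ligated dirhodium catalyst under acid-free high dilution secures it, and the para methyl makes both ortho bonds equivalent, so one regioisomer with the methyl at C8 should form.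

Step 4
Reactants: 6 rac-6-methyl-3,8a-dihydroazulen-1(2H)-one
Product: 7 6-methyl-3,4-dihydroazulen-1(2H)-one
Conditions: Et3N, CH2Cl2, rt
Reagents that add atoms: none
Why: Amine-catalysed prototropic shift through the extended enolate moves the C5 hydrogen to C10 and puts the tetrasubstituted C5=C1 alkene in conjugation with the C4 carbonyl, as established for the parent dihydroazulenone; the racemic C5 centre disappears.

Step 5
Reactants: 7 6-methyl-3,4-dihydroazulen-1(2H)-one; 8 trimethylaluminium
Product: 10 (3aR)-3a,6-dimethyl-1-(trimethylsilyloxy)-2,3,3a,4-tetrahydroazulene, via dimethylaluminium enolate 9 (not isolated)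
Conditions: 8 (1.5 equiv), Cu(O2CC4H3S) (copper thiophene-2-carboxylate, 5 mol%), phosphoramidite from 1,1'-bi-2-naphthol and bis(1-phenylethyl)amine (10 mol%, diastereomer with the axis unlike both amine centres, one enantiomer selected for 10), Et2O, −30 °C; then TMSOTf, −30 → 0 °C; Et3N, aq. NaHCO3
Reagents that add atoms: trimethylsilyl trifluoromethanesulfonate C[Si](C)(C)OS(=O)(=O)C(F)(F)F
Why: Proposed new method: the closest known reaction type is the copper/phosphoramidite-catalysed asymmetric conjugate addition of AlMe3 to β-substituted cyclic enones with quaternary-centre formation, not yet shown on an unactivated tetrasubstituted ring-fusion enone; it should transfer because AlMe3 activates the carbonyl as a Lewis acid and the small methyl group is delivered from a ligand-bound methylcopper π-complex to C1, the only electrophilic β position (the C6–C9 diene sits on the α carbon and offers no 1,6 path), so the ligand differentiates the two faces of the flat trienone and fixes C1, while O-silylation of the aluminium enolate stores the adduct as a trienol ether without yet committing C5.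

Step 6
Reactants: 10 (3aR)-3a,6-dimethyl-1-(trimethylsilyloxy)-2,3,3a,4-tetrahydroazulene
Product: 12 (3aR,8aR)-3a,6-dimethyl-3,3a,4,8a-tetrahydroazulen-1(2H)-one, via lithium enolate 11 (not isolated)
Conditions: MeLi, THF, 0 °C; then inverse addition to AcOH/THF, −78 °C
Reagents that add atoms: none
Why: Methyllithium cleaves the O–Si bond to the lithium trienolate, and kinetic protonation of such extended enolates occurs at the α carbon (C5), leaving the C6–C9 diene out of conjugation; the proton should enter anti to the neighbouring angular methyl, on the face flanked only by the tied-back ring methylene C10, which gives the trans ring fusion (regiospecific enolate generation followed by kinetic protonation).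

Step 7
Reactants: 12 (3aR,8aR)-3a,6-dimethyl-3,3a,4,8a-tetrahydroazulen-1(2H)-one; 13 isopropylmagnesium chloride
Product: 14 (1R,3aR,8aR)-3a,6-dimethyl-1-(propan-2-yl)-1,2,3,3a,4,8a-hexahydroazulen-1-ol
Conditions: 13, CeCl3 (anhydrous), THF, −78 °C, premixed; then 12, −78 → −40 °C; aq. NH4Cl
Reagents that add atoms: none
Why: The weakly basic organocerium reagent adds to the hindered, easily enolised ketone without deprotonating C5 or delivering hydride, and approaches C4 from the α face (side of the small axial H-5, anti to the pseudo-axial C1 methyl lying 1,3 across the cyclopentanone), giving the 4β-hydroxy-4α-isopropyl carbinol (1,2-addition of a Grignard-derived organocerium).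

Step 8
Reactants: 14 (1R,3aR,8aR)-3a,6-dimethyl-1-(propan-2-yl)-1,2,3,3a,4,8a-hexahydroazulen-1-ol
Product: 16 (1R,3aR,5S,8S,8aS)-3a,6-dimethyl-1-(propan-2-yl)-1,2,3,3a,4,5,8,8a-octahydroazulene-1,5,8-triol, via endoperoxide 15 (not isolated)
Conditions: O2, hν (visible), tetraphenylporphyrin (cat.), CH2Cl2, −40 °C; then Zn, AcOH, 0 °C → rt
Reagents that add atoms: dioxygen O=O
Why: Singlet oxygen adds suprafacially in a [4+2] cycloaddition across the s-cis C6=C7–C8=C9 diene from the α face, which carries only H-5 and the C2 methylene on the three-carbon bridge whereas the β face carries the axial C1 methyl and the fully substituted C4, so both C–O bonds should form cis and α; zinc in acetic acid then cleaves only the O–O bond with retention at C6 and C9.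

Step 9
Reactants: 16 (1R,3aR,5S,8S,8aS)-3a,6-dimethyl-1-(propan-2-yl)-1,2,3,3a,4,5,8,8a-octahydroazulene-1,5,8-triol
Product: 17 (1R,3aR,5S,8S,8aS)-1,8-dihydroxy-3a,6-dimethyl-1-(propan-2-yl)-1,2,3,3a,4,5,8,8a-octahydroazulen-5-yl acetate
Conditions: Ac2O (1.1 equiv), pyridine, CH2Cl2, −20 → 0 °C
Reagents that add atoms: acetic anhydride CC(=O)OC(C)=O
Why: Acylation under steric control: the C9 hydroxyl is flanked by the C10 methylene, the C6 hydroxyl sits next to C5 between two fully substituted carbons and the tertiary C4 hydroxyl is inert, so one equivalent of anhydride at low temperature should give the C9 monoacetate (selective O-acetylation).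

Step 10
Reactants: 18 4-hydroxybenzoic acid
Product: 20 4-[(tert-butyldimethylsilyl)oxy]benzoic acid, via bis-silylated ester 19 (not isolated)
Conditions: TBSCl (2.2 equiv), imidazole, DMF, rt; then AcOH/THF/H2O, rt
Reagents that add atoms: tert-butyldimethylsilyl chloride CC(C)(C)[Si](C)(C)Cl
Why: Exhaustive silylation followed by selective hydrolysis of the labile silyl ester, which is far more acid-sensitive than the aryl silyl ether, frees the carboxylic acid with the phenol still protected.

Step 11
Reactants: 17 (1R,3aR,5S,8S,8aS)-1,8-dihydroxy-3a,6-dimethyl-1-(propan-2-yl)-1,2,3,3a,4,5,8,8a-octahydroazulen-5-yl acetate; 20 4-[(tert-butyldimethylsilyl)oxy]benzoic acid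
Product: 21 (1R,3aR,5S,8S,8aS)-5-acetoxy-1-hydroxy-3a,6-dimethyl-1-(propan-2-yl)-1,2,3,3a,4,5,8,8a-octahydroazulen-8-yl 4-[(tert-butyldimethylsilyl)oxy]benzoate
Conditions: 20 (1.5 equiv), DCC, DMAP, CH2Cl2, rt
Reagents that add atoms: none
Why: Steglich esterification through the N-acylpyridinium ion acylates the remaining secondary C6 hydroxyl with retention (reaction at oxygen), the tertiary hydroxyl being unreactive under these conditions.

Step 12
Reactants: 21 (1R,3aR,5S,8S,8aS)-5-acetoxy-1-hydroxy-3a,6-dimethyl-1-(propan-2-yl)-1,2,3,3a,4,5,8,8a-octahydroazulen-8-yl 4-[(tert-butyldimethylsilyl)oxy]benzoate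
Product: 22 (1R,3aR,5S,8S,8aS)-5-acetoxy-1-hydroxy-3a,6-dimethyl-1-(propan-2-yl)-1,2,3,3a,4,5,8,8a-octahydroazulen-8-yl 4-hydroxybenzoate (CNP0305796.2)
Conditions: TBAF, AcOH (1:1), THF, 0 °C
Reagents that add atoms: none
Why: Fluoride cleaves the aryl silyl ether much faster than it touches the carboxylic esters, and the acetic acid buffer suppresses phenoxide- or fluoride-induced acyl transfer (silyl ether deprotection).

**Compound list**

1 | 3-(4-methylphenyl)propanoic acid | Cc1ccc(CCC(=O)O)cc1 | starting material
2 | 3-(4-methylphenyl)propanoyl chloride | Cc1ccc(CCC(=O)Cl)cc1 | intermediate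
3 | (trimethylsilyl)diazomethane | C[Si](C)(C)C=[N+]=[N-] | starting material
4 | 1-diazo-4-(4-methylphenyl)butan-2-one | Cc1ccc(CCC(=O)C=[N+]=[N-])cc1 | intermediate
5 | tricyclic norcaradiene tautomer of 6 (cyclopropane C1–C5–C6, racemic) | O=C1CCC23C=CC(C)=CC2C13 | intermediate
6 | rac-6-methyl-3,8a-dihydroazulen-1(2H)-one | O=C1CCC2=CC=C(C)C=CC12 | intermediate
7 | 6-methyl-3,4-dihydroazulen-1(2H)-one | O=C1CCC2=C1C=CC(C)=CC2 | intermediate
8 | trimethylaluminium | C[Al](C)C | starting material
9 | dimethylaluminium (3aR)-3a,6-dimethyl-2,3,3a,4-tetrahydroazulen-1-olate | CC1=CC[C@@]2(C)CCC(O[Al](C)C)=C2C=C1 | intermediate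
10 | (3aR)-3a,6-dimethyl-1-(trimethylsilyloxy)-2,3,3a,4-tetrahydroazulene | CC1=CC[C@@]2(C)CCC(O[Si](C)(C)C)=C2C=C1 | intermediate
11 | lithium (3aR)-3a,6-dimethyl-2,3,3a,4-tetrahydroazulen-1-olate | CC1=CC[C@@]2(C)CCC(O[Li])=C2C=C1 | intermediate
12 | (3aR,8aR)-3a,6-dimethyl-3,3a,4,8a-tetrahydroazulen-1(2H)-one (trans-fused) | CC1=CC[C@@]2(C)CCC(=O)[C@@H]2C=C1 | intermediate
13 | isopropylmagnesium chloride | CC(C)[Mg]Cl | starting material
14 | (1R,3aR,8aR)-3a,6-dimethyl-1-(propan-2-yl)-1,2,3,3a,4,8a-hexahydroazulen-1-ol | CC1=CC[C@@]2(C)CC[C@@](O)(C(C)C)[C@@H]2C=C1 | intermediate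
15 | (1R,3aR,5S,8S,8aS)-5,8-epidioxy-3a,6-dimethyl-1-(propan-2-yl)-1,2,3,3a,4,5,8,8a-octahydroazulen-1-ol | O3[C@H]1C[C@@]2(C)CC[C@@](O)(C(C)C)[C@@H]2[C@@H](O3)C=C1C | intermediate
16 | (1R,3aR,5S,8S,8aS)-3a,6-dimethyl-1-(propan-2-yl)-1,2,3,3a,4,5,8,8a-octahydroazulene-1,5,8-triol | O[C@H]1C[C@@]2(C)CC[C@@](O)(C(C)C)[C@@H]2[C@@H](O)C=C1C | intermediate
17 | (1R,3aR,5S,8S,8aS)-1,8-dihydroxy-3a,6-dimethyl-1-(propan-2-yl)-1,2,3,3a,4,5,8,8a-octahydroazulen-5-yl acetate | CC(=O)O[C@H]1C[C@@]2(C)CC[C@@](O)(C(C)C)[C@@H]2[C@@H](O)C=C1C | intermediate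
18 | 4-hydroxybenzoic acid | OC(=O)c1ccc(O)cc1 | starting material
19 | tert-butyldimethylsilyl 4-[(tert-butyldimethylsilyl)oxy]benzoate | CC(C)(C)[Si](C)(C)OC(=O)c1ccc(O[Si](C)(C)C(C)(C)C)cc1 | intermediate
20 | 4-[(tert-butyldimethylsilyl)oxy]benzoic acid | OC(=O)c1ccc(O[Si](C)(C)C(C)(C)C)cc1 | intermediate
21 | (1R,3aR,5S,8S,8aS)-5-acetoxy-1-hydroxy-3a,6-dimethyl-1-(propan-2-yl)-1,2,3,3a,4,5,8,8a-octahydroazulen-8-yl 4-[(tert-butyldimethylsilyl)oxy]benzoate | CC(=O)O[C@H]1C[C@@]2(C)CC[C@@](O)(C(C)C)[C@@H]2[C@@H](OC(=O)c2ccc(O[Si](C)(C)C(C)(C)C)cc2)C=C1C | intermediate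
22 | (1R,3aR,5S,8S,8aS)-5-acetoxy-1-hydroxy-3a,6-dimethyl-1-(propan-2-yl)-1,2,3,3a,4,5,8,8a-octahydroazulen-8-yl 4-hydroxybenzoate | CC(=O)O[C@H]1C[C@@]2(C)CC[C@@](O)(C(C)C)[C@@H]2[C@@H](OC(=O)c2ccc(O)cc2)C=C1C | target

**Step count and risks**

Total step count: 12. Longest linear sequence: 11 steps (steps 1–9, 11, 12); step 10 is a one-step side branch.

Steps most likely to fail:

1. Step 5. The methyl transfer to the tetrasubstituted enone may be too slow under catalysis, or may proceed with low facial discrimination. Fallback, setting out from 7: stoichiometric conjugate addition with MeMgBr, CuBr·SMe2 and TMSCl in THF at −78 °C, known for hindered ring-fusion enones, should give 10 as the racemate, that is together with the (3aS)-silyl enol ether F1. Steps 6 and 7 carried out on the racemate would give 12 together with the (3aS,8aS)-ketone F2, then 14 together with the (1S,3aS,8aS)-carbinol F3. Preparative chromatography on a chiral stationary phase would remove F3, and the route is rejoined at 14.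

2. Step 6. The proton may enter syn to the angular methyl, giving the cis ring fusion, or at C7/C9, giving conjugated dienones. Fallback, setting out from 10: C5 is set by separation and recycling instead of by a selective quench. The quenched mixture is chromatographed on deactivated silica, the trans ketone 12 is taken on, and the cis-fused (3aR,8aS)-ketone F4 is returned to 10 by soft enolisation (TMSOTf, Et3N, CH2Cl2, 0 °C) and resubmitted. The route is rejoined at 12.

3. Step 9. Acetylation may not discriminate between the two secondary allylic hydroxyls (reaction at C6 or double acetylation). Fallback, setting out from 15, isolated by omitting the zinc reduction in step 8: the two oxygens are differentiated by oxidation level.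
   - Kornblum–DeLaMare rearrangement (Et3N, CH2Cl2) removes the more exposed H-9 and should give the C9-keto C6-hydroxy enone F5.
   - Steglich esterification with 20 gives the C6 aroyl ester F6.
   - Luche reduction (NaBH4, CeCl3·7H2O, MeOH, −78 °C), with hydride expected anti to the axial C1 methyl, gives the 9β-alcohol F7.
   - Mitsunobu inversion with acetic acid (PPh3, DIAD) installs the 9α-acetate, and the route is rejoined at 21.

**Further compounds**

F1 | step 5 | (3aS)-3a,6-dimethyl-1-(trimethylsilyloxy)-2,3,3a,4-tetrahydroazulene (enantiomer of 10) | CC1=CC[C@]2(C)CCC(O[Si](C)(C)C)=C2C=C1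
F2 | step 5 | (3aS,8aS)-3a,6-dimethyl-3,3a,4,8a-tetrahydroazulen-1(2H)-one (enantiomer of 12) | CC1=CC[C@]2(C)CCC(=O)[C@H]2C=C1
F3 | step 5 | (1S,3aS,8aS)-3a,6-dimethyl-1-(propan-2-yl)-1,2,3,3a,4,8a-hexahydroazulen-1-ol (enantiomer of 14) | CC1=CC[C@]2(C)CC[C@](O)(C(C)C)[C@H]2C=C1
F4 | step 6 | (3aR,8aS)-3a,6-dimethyl-3,3a,4,8a-tetrahydroazulen-1(2H)-one (cis-fused C5 epimer of 12) | CC1=CC[C@@]2(C)CCC(=O)[C@H]2C=C1
F5 | step 9 | (1R,3aR,8S,8aS)-1,8-dihydroxy-3a,6-dimethyl-1-(propan-2-yl)-2,3,3a,4,8,8a-hexahydroazulen-5(1H)-one | O=C1C[C@@]2(C)CC[C@@](O)(C(C)C)[C@@H]2[C@@H](O)C=C1C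
F6 | step 9 | (1R,3aR,8S,8aS)-1-hydroxy-3a,6-dimethyl-5-oxo-1-(propan-2-yl)-1,2,3,3a,4,5,8,8a-octahydroazulen-8-yl 4-[(tert-butyldimethylsilyl)oxy]benzoate | O=C1C[C@@]2(C)CC[C@@](O)(C(C)C)[C@@H]2[C@@H](OC(=O)c2ccc(O[Si](C)(C)C(C)(C)C)cc2)C=C1C
F7 | step 9 | (1R,3aR,5R,8S,8aS)-1,5-dihydroxy-3a,6-dimethyl-1-(propan-2-yl)-1,2,3,3a,4,5,8,8a-octahydroazulen-8-yl 4-[(tert-butyldimethylsilyl)oxy]benzoate | O[C@@H]1C[C@@]2(C)CC[C@@](O)(C(C)C)[C@@H]2[C@@H](OC(=O)c2ccc(O[Si](C)(C)C(C)(C)C)cc2)C=C1C
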